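## Retrosynthetic overview

1. The 14-membered carbocycle is closed last, at C1–C14, by a 14-exo radical addition of a primary C14 radical to the β-carbon of an α-(phenylsulfonylmethyl)butenolide; loss of PhSO2• in the same step unveils the exo-methylene and sets C1 trans to C2.
2. The butenolide ring is formed just before that, by esterification of a vinyl carbinol with 2-[(phenylsulfonyl)methyl]acrylic acid and ring-closing metathesis.
3. C2 is set by a catalytic asymmetric vinylzinc addition to a C13 enal.
4. The chain (C6 and C10 stereocentres, all three E-alkenes) comes from two iterative asymmetric vinylogous Mukaiyama aldol reactions of one morpholine-amide dienolate; each amide is reduced to the next enal with Schwartz reagent.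
5. The first enal (C10–C14, carrying the iodide radical precursor) comes from but-3-yn-1-ol by Zr-catalysed carboalumination.

Assumption: compounds 1, 5, 6 and 15 and the usual reagents are commercial; atom labels C1–C17 in the text follow cembrane numbering (C1 = ring-fusion CH, C2 = lactone O–CH, methyls on C4/C8/C12, acetates on C6/C10, C17 = exo-methylene).

## Route

**Step 1**
Reactants: 1, but-3-yn-1-ol
Product: 2, (2E)-3-methylpent-2-ene-1,5-diol
Conditions: Me3Al (3 equiv), Cp2ZrCl2 (0.25 equiv), CH2Cl2, 0 °C→rt; then n-BuLi, (CH2O)n, THF, −78 °C→rt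
Reagents that add atoms: trimethylaluminium, C[Al](C)C; paraformaldehyde, C=O
Why: Negishi Zr-catalysed methylalumination is a syn carbometalation (Me to the internal, Al to the terminal carbon), so trapping the vinylalanate with formaldehyde with retention gives only the E trisubstituted alkene.

**Step 2**
Reactants: 2, (2E)-3-methylpent-2-ene-1,5-diol
Product: 3, (2E)-5-hydroxy-3-methylpent-2-enal
Conditions: MnO2, CH2Cl2, rt
Reagents that add atoms: none
Why: MnO2 allylic oxidation is selective for the allylic primary alcohol and leaves the homoallylic OH and the alkene geometry untouched.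

**Step 3**
Reactants: 3, (2E)-5-hydroxy-3-methylpent-2-enal
Product: 4, (2E)-5-iodo-3-methylpent-2-enal
Conditions: PPh3, I2, imidazole, CH2Cl2, 0 °C
Reagents that add atoms: iodine, II
Why: Garegg–Samuelsson (Appel-type) iodination of the primary alcohol is near-neutral and tolerated by the enal; it installs the radical precursor at C14.

**Step 4**
Reactants: 5, 3-methylbut-2-enoyl chloride; 6, morpholine
Product: 7, 3-methyl-1-(morpholin-4-yl)but-2-en-1-one
Conditions: Et3N, CH2Cl2, 0 °C
Reagents that add atoms: none
Why: Simple N-acylation of a secondary amine by an acid chloride.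

**Step 5**
Reactants: 7, 3-methyl-1-(morpholin-4-yl)but-2-en-1-one
Product: 8, 4-[(1Z)-1-(tert-butyldimethylsilyloxy)-3-methylbuta-1,3-dien-1-yl]morpholine
Conditions: LDA, THF, −78 °C; TBSCl, DMPU
Reagents that add atoms: tert-butyldimethylsilyl chloride, CC(C)(C)[Si](C)(C)Cl
Why: γ-Deprotonation of the senecioyl amide and O-silylation gives the cross-conjugated N,O-silyl ketene aminal (extended enolate), Z as is usual for amide enolates.

**Step 6**
Reactants: 4, (2E)-5-iodo-3-methylpent-2-enal; 8, silyl dienol ether
Product: 9, (2E,5S,6E)-5-hydroxy-9-iodo-3,7-dimethyl-1-(morpholin-4-yl)nona-2,6-dien-1-one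
Conditions: SiCl4 (1.5 equiv), Denmark binaphthyldiamine bisphosphoramide (5 mol %, the antipode that adds to the Si face, expected (S,S)), i-Pr2NEt, CH2Cl2, −78 °C; aq. KF/NaHCO3
Reagents that add atoms: none
Why: Lewis-base-activated SiCl4 vinylogous Mukaiyama aldol: the dienolate reacts only at its γ-CH2 through the s-trans diene (E-enamide), and the chiral phosphoramide-bound silyl cation directs Si-face attack on the enal to give the 5S carbinol (C10).

**Step 7**
Reactants: 9, hydroxy enamide
Product: 10, (2E,5S,6E)-5-hydroxy-9-iodo-3,7-dimethylnona-2,6-dienal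
Conditions: Cp2Zr(H)Cl (2.5 equiv), THF, rt, 20 min; silica gel work-up
Reagents that add atoms: none
Why: Schwartz-reagent reduction of a tertiary amide stops at a stable zirconated hemiaminal that releases the aldehyde on work-up; one extra equivalent covers the free OH, and the short contact time spares the iodide and trisubstituted alkenes.

**Step 8**
Reactants: 10, hydroxy enal; 8, silyl dienol ether
Product: 11, (2E,5S,6E,9S,10E)-5,9-dihydroxy-13-iodo-3,7,11-trimethyl-1-(morpholin-4-yl)trideca-2,6,10-trien-1-one
Conditions: SiCl4 (2.5 equiv), same bisphosphoramide antipode (5 mol %), i-Pr2NEt (1.5 equiv), CH2Cl2, −78 °C; aq. KF/NaHCO3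
Reagents that add atoms: none
Why: Second vinylogous Mukaiyama aldol; the extra SiCl4/amine masks the free hydroxyl in situ as its trichlorosilyl ether (cleaved on work-up), and the same catalyst again gives Si-face attack, so the new carbinol (C6) is S under catalyst control.

**Step 9**
Reactants: 11, diol amide
Product: 12, (2E,5S,6E,9S,10E)-13-iodo-3,7,11-trimethyl-1-(morpholin-4-yl)-1-oxotrideca-2,6,10-triene-5,9-diyl diacetate
Conditions: Ac2O, Et3N, DMAP (cat.), CH2Cl2, 0 °C
Reagents that add atoms: acetic anhydride, CC(=O)OC(C)=O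
Why: DMAP-catalysed acylation installs both target acetates in one operation without touching the stereocentres.

**Step 10**
Reactants: 12, diacetoxy amide
Product: 13, (2E,5S,6E,9S,10E)-13-iodo-3,7,11-trimethyl-1-oxotrideca-2,6,10-triene-5,9-diyl diacetate
Conditions: Cp2Zr(H)Cl (1.5 equiv), THF, rt, 20 min
Reagents that add atoms: none
Why: Schwartz amide-to-aldehyde reduction is chemoselective for tertiary amides over esters, so the two acetates survive.

**Step 11**
Reactants: 13, diacetoxy enal
Product: 14, (3R,4E,7S,8E,11S,12E)-3-hydroxy-15-iodo-5,9,13-trimethylpentadeca-1,4,8,12-tetraene-7,11-diyl diacetate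
Conditions: Zn(CH=CH2)2 (2.5 equiv), (+)-MIB (10 mol %), toluene, −30→0 °C; buffered work-up
Reagents that add atoms: divinylzinc, C=C[Zn]C=C
Why: Amino-alcohol-catalysed (Noyori/Oppolzer-type) 1,2-addition of a vinylzinc; the ligand antipode directs Re-face attack to give the 3R carbinol (C2 of the target), and the diorganozinc does not touch acetates or the alkyl iodide.

**Step 12**
Reactants: 15, 2-(bromomethyl)acrylic acid
Product: 16, 2-[(phenylsulfonyl)methyl]prop-2-enoic acid
Conditions: PhSO2Na (2 equiv), MeOH, reflux; acidify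
Reagents that add atoms: sodium benzenesulfinate, [Na+].[O-]S(=O)c1ccccc1
Why: S-alkylation of the sulfinate by the activated allylic bromide (SN2 and SN2′ give the same product).

**Step 13**
Reactants: 14, vinyl carbinol; 16, sulfonyl acrylic acid
Product: 17, (3R,4E,7S,8E,11S,12E)-7,11-bis(acetyloxy)-15-iodo-5,9,13-trimethylpentadeca-1,4,8,12-tetraen-3-yl 2-[(phenylsulfonyl)methyl]prop-2-enoate
Conditions: EDC·HCl, DMAP (cat.), CH2Cl2, 0 °C
Reagents that add atoms: none
Why: Steglich-type esterification acylates oxygen with retention at the carbinol and avoids acid that would ionise the bis-allylic alcohol.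

**Step 14**
Reactants: 17, diene ester
Product: 18, (5S)-5-[(1E,4S,5E,8S,9E)-4,8-bis(acetyloxy)-12-iodo-2,6,10-trimethyldodeca-1,5,9-trien-1-yl]-3-[(phenylsulfonyl)methyl]furan-2(5H)-one
Conditions: Hoveyda–Grubbs II (10 mol %), 1,4-benzoquinone (20 mol %), toluene, 80 °C, 5 mM
Reagents that add atoms: none
Why: Ring-closing metathesis between the vinyl group and the acrylate gives the butenolide with loss of ethylene; the E-trisubstituted chain alkenes cannot compete (closure onto them would need a trans-cycloalkene or a macrocycle), and the stereocentre is not involved.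

**Step 15**
Reactants: 18, iodo butenolide sulfone
Product: 19, target, (3aR,6E,8S,10E,12S,14E,15aS)-6,10,14-trimethyl-3-methylidene-2-oxo-2,3,3a,4,5,8,9,12,13,15a-decahydrocyclotetradeca[b]furan-8,12-diyl diacetate (1R,2S,6S,10S in cembrane numbering)
Conditions: (Bu3Sn)2 (1.5 equiv), hν (sunlamp, Pyrex), PhH, 1 mM, 25–40 °C
Reagents that add atoms: none
Why: Proposed new method: Bu3Sn• abstracts iodine to give the nucleophilic primary C14 radical, which adds 14-exo-trig to the electron-poor β-carbon (C1) of the butenolide on the face anti to the C2 side chain (torsionally favoured, giving the trans ring fusion and 1R); the α-lactone radical then expels PhSO2•, revealing the exo-methylene, and PhSO2• regenerates Bu3Sn• from the ditin, with no H-donor present to reduce the radical prematurely; the closest known chemistry is intermolecular radical allylation of alkyl iodides with 2-(sulfonylmethyl)acrylates (SH2′ addition–fragmentation), trans-selective radical additions to γ-substituted butenolides, and radical macrocyclisations onto electron-poor alkenes.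

## Compound list

1 | but-3-yn-1-ol | C#CCCO | starting material
2 | (2E)-3-methylpent-2-ene-1,5-diol | OC/C=C(\C)CCO | intermediate
3 | (2E)-5-hydroxy-3-methylpent-2-enal | O=C/C=C(\C)CCO | intermediate
4 | (2E)-5-iodo-3-methylpent-2-enal | O=C/C=C(\C)CCI | intermediate
5 | 3-methylbut-2-enoyl chloride | CC(C)=CC(=O)Cl | starting material
6 | morpholine | C1COCCN1 | starting material
7 | 3-methyl-1-(morpholin-4-yl)but-2-en-1-one | CC(C)=CC(=O)N1CCOCC1 | intermediate
8 | 4-[(1Z)-1-(tert-butyldimethylsilyloxy)-3-methylbuta-1,3-dien-1-yl]morpholine | C=C(C)/C=C(/N1CCOCC1)O[Si](C)(C)C(C)(C)C | intermediate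
9 | (2E,5S,6E)-5-hydroxy-9-iodo-3,7-dimethyl-1-(morpholin-4-yl)nona-2,6-dien-1-one | O=C(N1CCOCC1)/C=C(\C)C[C@H](O)/C=C(\C)CCI | intermediate
10 | (2E,5S,6E)-5-hydroxy-9-iodo-3,7-dimethylnona-2,6-dienal | O=C/C=C(\C)C[C@H](O)/C=C(\C)CCI | intermediate
11 | (2E,5S,6E,9S,10E)-5,9-dihydroxy-13-iodo-3,7,11-trimethyl-1-(morpholin-4-yl)trideca-2,6,10-trien-1-one | O=C(N1CCOCC1)/C=C(\C)C[C@H](O)/C=C(\C)C[C@H](O)/C=C(\C)CCI | intermediate
12 | (2E,5S,6E,9S,10E)-13-iodo-3,7,11-trimethyl-1-(morpholin-4-yl)-1-oxotrideca-2,6,10-triene-5,9-diyl diacetate | O=C(N1CCOCC1)/C=C(\C)C[C@H](OC(C)=O)/C=C(\C)C[C@H](OC(C)=O)/C=C(\C)CCI | intermediate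
13 | (2E,5S,6E,9S,10E)-13-iodo-3,7,11-trimethyl-1-oxotrideca-2,6,10-triene-5,9-diyl diacetate | O=C/C=C(\C)C[C@H](OC(C)=O)/C=C(\C)C[C@H](OC(C)=O)/C=C(\C)CCI | intermediate
14 | (3R,4E,7S,8E,11S,12E)-3-hydroxy-15-iodo-5,9,13-trimethylpentadeca-1,4,8,12-tetraene-7,11-diyl diacetate | C=C[C@@H](O)/C=C(\C)C[C@H](OC(C)=O)/C=C(\C)C[C@H](OC(C)=O)/C=C(\C)CCI | intermediate
15 | 2-(bromomethyl)acrylic acid | C=C(CBr)C(=O)O | starting material
16 | 2-[(phenylsulfonyl)methyl]prop-2-enoic acid | C=C(CS(=O)(=O)c1ccccc1)C(=O)O | intermediate
17 | (3R,4E,7S,8E,11S,12E)-7,11-bis(acetyloxy)-15-iodo-5,9,13-trimethylpentadeca-1,4,8,12-tetraen-3-yl 2-[(phenylsulfonyl)methyl]prop-2-enoate | C=C[C@@H](OC(=O)C(=C)CS(=O)(=O)c1ccccc1)/C=C(\C)C[C@H](OC(C)=O)/C=C(\C)C[C@H](OC(C)=O)/C=C(\C)CCI | intermediate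
18 | (5S)-5-[(1E,4S,5E,8S,9E)-4,8-bis(acetyloxy)-12-iodo-2,6,10-trimethyldodeca-1,5,9-trien-1-yl]-3-[(phenylsulfonyl)methyl]furan-2(5H)-one | O=C1O[C@@H](/C=C(\C)C[C@H](OC(C)=O)/C=C(\C)C[C@H](OC(C)=O)/C=C(\C)CCI)C=C1CS(=O)(=O)c1ccccc1 | intermediate
19 | (3aR,6E,8S,10E,12S,14E,15aS)-6,10,14-trimethyl-3-methylidene-2-oxo-2,3,3a,4,5,8,9,12,13,15a-decahydrocyclotetradeca[b]furan-8,12-diyl diacetate (CID11069750) | C=C1C(=O)O[C@H]2/C=C(\C)C[C@H](OC(C)=O)/C=C(\C)C[C@H](OC(C)=O)/C=C(\C)CC[C@H]12 | target

## Summary

Total steps: 15.
Longest linear sequence: 12 (steps 1–3, 6–11, 13–15); steps 4–5 and 12 are side branches.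

Three steps most likely to fail:

1. **Step 15 (radical macrocyclisation).** Risks are oligomerisation if the 14-exo addition is slow, E/Z erosion at C11=C12 through reversible 3-exo closure of the homoallylic radical, and cis/trans leakage at C1. Fallback: move the ring closure to C1–C2. Elaborate the C14 terminus into a (Z)-2-(bromomethyl)enoate (aldehyde, Baylis–Hillman adduct, SN2′ bromide) and cyclise it onto the C2 enal with CrCl2 in an intramolecular Barbier allylation–lactonisation.

2. **Step 14 (RCM).** A trisubstituted butenolide bearing a CH2SO2Ph group on a bis-allylic ester is a demanding closure. Fallback: build the lactone without metathesis. Add methyl propiolate to enal 13 under Zn–ProPhenol catalysis, then Lindlar semihydrogenation/lactonisation to the α-unsubstituted butenolide; run the macrocyclisation as a reductive Giese cyclisation ((TMS)3SiH) and add the methylene afterwards by Eschenmoser methylenation, with the hydroxyls carried as silyl ethers and acetylated last.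

3. **Step 11 (asymmetric vinylation).** The ee on a β,β-disubstituted enal is uncertain and the bis-allylic alcohol is acid-labile. Fallback: Zn–ProPhenol addition of trimethylsilylacetylene to enal 13, then desilylation and Lindlar semi-reduction to the same vinyl carbinol 14.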